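The route rests on cutting the pyran ring at C3–C4 and O1–C8a. Ring A then arrives as a 2-fluorobenzaldehyde (C4 as the formyl carbon, C8a as C–F) and the O1–C2–C3 unit as a β-oxido alkyllithium, a 1,3-C,O-dinucleophile. In one flask the carbanion adds to the aldehyde, the tertiary alkoxide closes the pyran ring by SNAr at C8a, and acid removes the C4 hydroxyl, which sits ortho to O1 and para to O7, to leave the C3=C4 olefin. The key step thus exploits the ortho relation of C4 and C8a on ring A and the 1,3 relation of O1 and C3. A bromine kept at C5 later takes the 4-hydroxyphenethyl arm by B-alkyl Suzuki coupling.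

Key step: step 3

Numbering: atom labels follow the 2H-chromene ring of the target (O1, C2, C3, C4, C4a, C5 to C8, C8a); ring A is the benzo ring. The target has no stereocenter, and the ring fixes the C3=C4 olefin as cis.

Step 1
Reactants: 1 3-bromo-5-fluorophenol; 2 1-bromo-3-methylbut-2-ene (prenyl bromide)
Product: 3 1-bromo-3-fluoro-5-[(3-methylbut-2-en-1-yl)oxy]benzene
Conditions: K2CO3, acetone, 50 °C
Reagents that add atoms: none
Why: Williamson ether synthesis: the potassium phenoxide of 1 should displace bromide from the primary allylic bromide 2 by SN2 at oxygen, which leaves both aryl halogens untouched.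

Step 2
Reactants: 3 1-bromo-3-fluoro-5-[(3-methylbut-2-en-1-yl)oxy]benzene
Product: 6 2-bromo-6-fluoro-4-[(3-methylbut-2-en-1-yl)oxy]benzaldehyde, via aryllithium 4 (not isolated), via lithium hemiaminolate 5 (not isolated)
Conditions: LiN(i-Pr)2 (LDA), THF, −78 °C; then DMF, −78 to −40 °C; then 1 M HCl, 0 °C
Reagents that add atoms: N,N-dimethylformamide CN(C)C=O
Why: Deprotonative ortho-lithiation followed by formylation with DMF: the C–H flanked by fluorine and bromine is the most acidic ring position through the inductive effect of both halogens, and at −78 °C the ortho-halo aryllithium should neither lose lithium halide nor attack the allyl ether before DMF traps it.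

Step 3
Reactants: 6 2-bromo-6-fluoro-4-[(3-methylbut-2-en-1-yl)oxy]benzaldehyde; 7 1-chloro-2-methylpropan-2-ol
Product: 12 5-bromo-2,2-dimethyl-7-[(3-methylbut-2-en-1-yl)oxy]-2H-chromene, via lithium chlorohydrin alkoxide 8 (not isolated), via dilithio reagent 9 (not isolated), via dilithium 1,3-diolate 10 (not isolated), via chroman-4-ol 11 (not isolated)
Conditions: 7, n-BuLi, THF, −78 °C; Li powder, 4,4'-di-tert-butylbiphenyl (5 mol %), −78 °C; solution filtered onto 6, THF, −78 °C; then KOt-Bu, DMPU, 65 °C; then aq. HCl (pH 1), 40 °C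
Reagents that add atoms: none
Why: Reductive lithiation of the lithium alkoxide of 7 should give the β-oxido alkyllithium 9, whose carbanion adds to the formyl carbon C4 of 6 (C3–C4) faster than it can exchange with the aryl bromide; KOt-Bu then converts the tertiary alkoxide O1 into its potassium salt, which displaces fluoride at C8a by addition–elimination SNAr (O1–C8a), and acid ionises the C4 hydroxyl to a benzylic cation that loses H-3 to give the C3=C4 olefin. The closest known reaction types are the 1,2-addition of β-oxido organolithiums to aldehydes, the intramolecular SNAr etherification of fluoroarenes to chromans and the acid dehydration of 2,2-dimethylchroman-4-ols. The pyran ring closes by a 6-exo-trig ipso attack of O1 on the arene carbon C8a, helped by the gem-dimethyl group and by the inductive pull of the meta bromine and meta allyloxy substituents. The C4 carbinol centre is formed racemic and is erased in the dehydration, so no stereocontrol is needed. The step needs site selectivity between the two halogens ortho to C4a: fluoride, not bromide, should be displaced because addition to the C–F carbon is the faster step of SNAr, and only O1 can reach C8a in a six-membered ring, since the C4 alkoxide would have to form a four-membered ring. Ring closure before olefin formation guarantees the cis olefin, and the dehydration is regiospecific because C2 is quaternary and the cation is stabilised by O1 (ortho) and O7 (para).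

Step 4
Reactants: 12 5-bromo-2,2-dimethyl-7-[(3-methylbut-2-en-1-yl)oxy]-2H-chromene; 13 4-ethenylphenyl acetate (4-acetoxystyrene)
Product: 16 4-{2-[2,2-dimethyl-7-[(3-methylbut-2-en-1-yl)oxy]-2H-chromen-5-yl]ethyl}phenol (CNP0337021.0), via alkylborane 14 (not isolated), via aryl acetate 15 (not isolated)
Conditions: 13, 9-BBN, THF, 0 to 25 °C; then 12, Pd(dppf)Cl2 (5 mol %), K3PO4 (3 M aq.), THF–DMF, 65 °C; aq. NH4Cl work-up
Reagents that add atoms: none
Why: Anti-Markovnikov hydroboration of styrene 13 with 9-BBN followed by B-alkyl Suzuki–Miyaura coupling at the C5 bromide should join the arm without exposing the prenyl or chromene olefins to free B–H, and the aqueous phosphate base at 65 °C should hydrolyse the aryl acetate in the same pot to free the phenol.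

Compound list
1 | 3-bromo-5-fluorophenol | Oc1cc(F)cc(Br)c1 | starting material
2 | 1-bromo-3-methylbut-2-ene (prenyl bromide) | CC(C)=CCBr | starting material
3 | 1-bromo-3-fluoro-5-[(3-methylbut-2-en-1-yl)oxy]benzene | CC(C)=CCOc1cc(F)cc(Br)c1 | intermediate
4 | {2-bromo-6-fluoro-4-[(3-methylbut-2-en-1-yl)oxy]phenyl}lithium | [Li]c1c(F)cc(OCC=C(C)C)cc1Br | intermediate
5 | lithium {2-bromo-6-fluoro-4-[(3-methylbut-2-en-1-yl)oxy]phenyl}(dimethylamino)methanolate (racemic) | CN(C)C(O[Li])c1c(F)cc(OCC=C(C)C)cc1Br | intermediate
6 | 2-bromo-6-fluoro-4-[(3-methylbut-2-en-1-yl)oxy]benzaldehyde | O=Cc1c(F)cc(OCC=C(C)C)cc1Br | intermediate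
7 | 1-chloro-2-methylpropan-2-ol | CC(C)(O)CCl | starting material
8 | lithium 1-chloro-2-methylpropan-2-olate | CC(C)(CCl)O[Li] | intermediate
9 | lithium 1-lithio-2-methylpropan-2-olate | [Li]CC(C)(C)O[Li] | intermediate
10 | dilithium 1-{2-bromo-6-fluoro-4-[(3-methylbut-2-en-1-yl)oxy]phenyl}-3-methylbutane-1,3-diolate (racemic) | CC(C)=CCOc1cc(F)c(C(O[Li])CC(C)(C)O[Li])c(Br)c1 | intermediate
11 | 5-bromo-2,2-dimethyl-7-[(3-methylbut-2-en-1-yl)oxy]-3,4-dihydro-2H-chromen-4-ol (racemic) | CC(C)=CCOc1cc(Br)c2C(O)CC(C)(C)Oc2c1 | intermediate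
12 | 5-bromo-2,2-dimethyl-7-[(3-methylbut-2-en-1-yl)oxy]-2H-chromene | CC(C)=CCOc1cc(Br)c2C=CC(C)(C)Oc2c1 | intermediate
13 | 4-ethenylphenyl acetate | CC(=O)Oc1ccc(C=C)cc1 | starting material
14 | 4-[2-(9-borabicyclo[3.3.1]nonan-9-yl)ethyl]phenyl acetate | CC(=O)Oc1ccc(CCB2C3CCCC2CCC3)cc1 | intermediate
15 | 4-{2-[2,2-dimethyl-7-[(3-methylbut-2-en-1-yl)oxy]-2H-chromen-5-yl]ethyl}phenyl acetate | CC(C)=CCOc1cc(CCc2ccc(OC(C)=O)cc2)c2C=CC(C)(C)Oc2c1 | intermediate
16 | 4-{2-[2,2-dimethyl-7-[(3-methylbut-2-en-1-yl)oxy]-2H-chromen-5-yl]ethyl}phenol | CC(C)=CCOc1cc(CCc2ccc(O)cc2)c2c(c1)OC(C)(C)C=C2 | target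

Total step count: 4. Longest linear sequence: 4 steps (1 → 3 → 6 → 12 → 16); compounds 2, 7 and 13 are commercial and enter directly.

Steps most likely to fail

Step 3. The β-oxido alkyllithium may lose lithium oxide to isobutene before it adds. Ring closure at C8a may also be slow, because once the formyl group has been consumed the fluoride is only inductively activated and the substrate carries a second alkoxide. The electron-rich chromene may oligomerise during the acid dehydration. The fallback sets out from 6 and comes back at 12. The fluoride of 6, still activated by the formyl group, is displaced first by the potassium alkoxide of 2-methylbut-3-en-2-ol (KH, THF, 0 °C) to give 2-bromo-6-[(2-methylbut-3-en-2-yl)oxy]-4-[(3-methylbut-2-en-1-yl)oxy]benzaldehyde F1. Wittig methylenation (Ph3PCH3Br, KOt-Bu, THF, 0 °C) should then give 1-bromo-2-ethenyl-3-[(2-methylbut-3-en-2-yl)oxy]-5-[(3-methylbut-2-en-1-yl)oxy]benzene F2. Ring-closing olefin metathesis with the second-generation Grubbs catalyst (CH2Cl2, 40 °C) closes C3=C4 with loss of ethene and returns 12.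

Step 2. Metalation may occur at a ring C–H next to the ether oxygen instead, or the ortho-halo aryllithium may lose lithium halide to an aryne before it is trapped. The fallback sets out from 1 and comes back at 6. Para-bromination of 1 with N-bromosuccinimide (MeCN, 0 °C) should give 3,4-dibromo-5-fluorophenol F3. O-Alkylation with 2 (K2CO3, acetone) gives 1,2-dibromo-3-fluoro-5-[(3-methylbut-2-en-1-yl)oxy]benzene F4. Bromine–magnesium exchange with i-PrMgCl·LiCl (THF, −40 °C) should take the bromine flanked by fluorine and bromine, and a DMF quench then gives 6.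

Step 4. Oxidative addition at the hindered, electron-rich C5–Br bond beside the ring fusion may be slow, so that protodeboronation of the alkylborane or olefin migration by palladium hydride takes over. The fallback sets out from 6 and comes back at 16. The coupling is moved to the aldehyde stage, where the C–Br bond is activated by the ortho formyl group. Aldehyde 6 and alkylborane 14 (Pd(dppf)Cl2, K3PO4, THF–DMF, 50 °C) should give 4-{2-[3-fluoro-2-formyl-5-[(3-methylbut-2-en-1-yl)oxy]phenyl]ethyl}phenyl acetate F5. Its acetate is cleaved (K2CO3, MeOH, 25 °C) to 2-fluoro-6-[2-(4-hydroxyphenyl)ethyl]-4-[(3-methylbut-2-en-1-yl)oxy]benzaldehyde F6. After deprotonation of the phenol with NaH, F6 is carried through the annulation of step 3 (reagent 9; KOt-Bu, DMPU; acid) to give 16 directly.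

Further compounds
F1 | step 3 | 2-bromo-6-[(2-methylbut-3-en-2-yl)oxy]-4-[(3-methylbut-2-en-1-yl)oxy]benzaldehyde | CC(C)=CCOc1cc(OC(C)(C)C=C)c(C=O)c(Br)c1
F2 | step 3 | 1-bromo-2-ethenyl-3-[(2-methylbut-3-en-2-yl)oxy]-5-[(3-methylbut-2-en-1-yl)oxy]benzene | CC(C)=CCOc1cc(OC(C)(C)C=C)c(C=C)c(Br)c1
F3 | step 2 | 3,4-dibromo-5-fluorophenol | Oc1cc(F)c(Br)c(Br)c1
F4 | step 2 | 1,2-dibromo-3-fluoro-5-[(3-methylbut-2-en-1-yl)oxy]benzene | CC(C)=CCOc1cc(F)c(Br)c(Br)c1
F5 | step 4 | 4-{2-[3-fluoro-2-formyl-5-[(3-methylbut-2-en-1-yl)oxy]phenyl]ethyl}phenyl acetate | CC(C)=CCOc1cc(F)c(C=O)c(CCc2ccc(OC(C)=O)cc2)c1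
F6 | step 4 | 2-fluoro-6-[2-(4-hydroxyphenyl)ethyl]-4-[(3-methylbut-2-en-1-yl)oxy]benzaldehyde | CC(C)=CCOc1cc(F)c(C=O)c(CCc2ccc(O)cc2)c1
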